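**Retrosynthetic overview**
1. Target ⇐ selective acetylation of the two primary allylic alcohols (C14, C15) of a triol lactone ⇐ global desilylation of a tris-TBS lactone.
2. Tris-TBS lactone ⇐ one operation on an acyclic ω-formyl 2-(methoxycarbonyl)allylboronate: intramolecular allylboration closes the ten-membered carbocycle (C7–C8), then the boron alkoxide closes the γ-lactone (O8–C12); C7 and C8 are set from C6.
3. Allylboronate ⇐ conjugate hydroalumination/borylmethylation (adds C13) of a γ-silyloxy ynoate ⇐ enantioselective addition of methyl propiolate to a C6 enal (sets C6).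
4. Enal chain ⇐ B-alkyl Suzuki–Miyaura union (C1–C2) of a 2-vinyl allylic alcohol (C2–C6, C15) with a (Z)-alkenyl iodide (C8–C10, C1, C14); each comes from anti-carbomagnesiation of a propargylic alcohol, which fixes both trisubstituted alkenes.
5. Ring order: no ring before the key step; there the carbocycle forms first and the lactone second, in the same flask.

Numbering used: germacrane positions (ring C1–C10; C11–C13 the acrylate unit with C12 the carbonyl; C14 on C10; C15 on C4). TBS = tert-butyl(dimethyl)silyl, Bpin = 4,4,5,5-tetramethyl-1,3,2-dioxaborolan-2-yl, 9-BBN = 9-borabicyclo[3.3.1]nonane.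

Assumption: (S,S)-ProPhenol is taken as the ligand enantiomer that delivers the alkynylzinc to the Si face of the enal (giving 6R); if the observed sense is opposite, (R,R)-ProPhenol is used with nothing else changed.

**Route**

Step 1
Reactants: 1 3,3-diethoxyprop-1-yne; 2 paraformaldehyde
Product: 4 4,4-diethoxybut-2-yn-1-ol, via lithium acetylide 3 (not isolated)
Conditions: n-BuLi, THF, −78 °C; then 2, −78 °C → rt; H2O work-up
Reagents that add atoms: none
Why: the lithium acetylide adds to formaldehyde (acetylide hydroxymethylation), giving the propargylic alcohol that carries C15, C4, C5 and the masked C6 aldehyde; no stereocenter.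

Step 2
Reactants: 4 4,4-diethoxybut-2-yn-1-ol; 5 vinylmagnesium chloride
Product: 7 (2E)-2-ethenyl-4,4-diethoxybut-2-en-1-ol, via magnesium chelate 6 (not isolated)
Conditions: 5 (3.5 equiv), THF/toluene, 70 °C; H2O work-up
Reagents that add atoms: none
Why: alkoxide-directed anti-carbomagnesiation of a propargylic alcohol puts the vinyl group on the carbon next to CH2O and magnesium (then H) on the distal carbon in a five-membered chelate, which fixes the C4=C5 geometry (C3 branch cis to C6, CH2OH trans to C6).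

Step 3
Reactants: 8 prop-2-yn-1-ol; 9 (1,3-dioxolan-2-ylmethyl)magnesium bromide
Product: 11 (2Z)-2-(1,3-dioxolan-2-ylmethyl)-3-iodoprop-2-en-1-ol, via magnesium chelate 10 (not isolated)
Conditions: 9 (2.5 equiv), CuI (10 mol%), THF/Et2O, 0 °C → rt; then I2, −20 °C → rt; H2O work-up
Reagents that add atoms: iodine, SMILES II
Why: CuI-catalysed anti-carbomagnesiation of propargyl alcohol gives the chelated (Z)-alkenylmagnesium, and iodinolysis with retention gives the (Z)-iodide, so C14 ends cis to the future C2 and C9 trans to it (C10=C1 geometry), with C8 carried as a dioxolane.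

Step 4
Reactants: 7 (2E)-2-ethenyl-4,4-diethoxybut-2-en-1-ol; 11 (2Z)-2-(1,3-dioxolan-2-ylmethyl)-3-iodoprop-2-en-1-ol
Product: 13 (2Z,6E)-8,8-diethoxy-2-(1,3-dioxolan-2-ylmethyl)-6-(hydroxymethyl)octa-2,6-dien-1-ol, via bis(9-BBN) adduct 12 (not isolated)
Conditions: 7 (1.2 equiv), 9-BBN (2.3 equiv), THF, 0 °C → rt; then 11, Pd(dppf)Cl2 (5 mol%), AsPh3, Cs2CO3, DMF/H2O, rt
Reagents that add atoms: none
Why: 9-BBN adds anti-Markovnikov to the terminal vinyl group only (the trisubstituted alkene is inert), and the primary alkylborane couples with the alkenyl iodide with retention (B-alkyl Suzuki–Miyaura coupling), forming C1–C2 without touching either trisubstituted alkene.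

Step 5
Reactants: 13 (2Z,6E)-8,8-diethoxy-2-(1,3-dioxolan-2-ylmethyl)-6-(hydroxymethyl)octa-2,6-dien-1-ol
Product: 14 2-[(2Z,6E)-2,6-bis(TBSO-methyl)-8,8-diethoxyocta-2,6-dien-1-yl]-1,3-dioxolane
Conditions: TBSCl (2.4 equiv), imidazole, DMF, rt
Reagents that add atoms: TBSCl, SMILES CC(C)(C)[Si](C)(C)Cl
Why: routine silylation of two primary allylic alcohols under conditions to which both acetals are inert.

Step 6
Reactants: 14 2-[(2Z,6E)-2,6-bis(TBSO-methyl)-8,8-diethoxyocta-2,6-dien-1-yl]-1,3-dioxolane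
Product: 15 (2E,6Z)-8-(TBSO)-3-(TBSO-methyl)-7-(1,3-dioxolan-2-ylmethyl)octa-2,6-dienal
Conditions: SiO2, 10% aq. oxalic acid, CH2Cl2, rt
Reagents that add atoms: water, SMILES O
Why: the acyclic, allylic diethyl acetal ionises far faster than the saturated cyclic dioxolane, so mild supported acid releases only the C6 enal (chemoselective acetal hydrolysis) and leaves the silyl ethers and alkene geometry intact.

Step 7
Reactants: 15 (2E,6Z)-8-(TBSO)-3-(TBSO-methyl)-7-(1,3-dioxolan-2-ylmethyl)octa-2,6-dienal; 16 methyl prop-2-ynoate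
Product: 18 methyl (4R,5E,9Z)-4-hydroxy-11-(TBSO)-6-(TBSO-methyl)-10-(1,3-dioxolan-2-ylmethyl)undeca-5,9-dien-2-ynoate, via alkynylzinc 17 (not isolated)
Conditions: 16 (3 equiv), Me2Zn (3 equiv), (S,S)-ProPhenol (20 mol%), Ph3PO (40 mol%), toluene, 4 °C; H2O work-up
Reagents that add atoms: none
Why: catalytic enantioselective alkynylation, in which the dinuclear zinc–ProPhenol complex delivers the zinc propiolate 1,2 to one face of the enal and so sets C6 as R.

Step 8
Reactants: 18 methyl (4R,5E,9Z)-4-hydroxy-11-(TBSO)-6-(TBSO-methyl)-10-(1,3-dioxolan-2-ylmethyl)undeca-5,9-dien-2-ynoate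
Product: 19 methyl (4R,5E,9Z)-4,11-bis(TBSO)-6-(TBSO-methyl)-10-(1,3-dioxolan-2-ylmethyl)undeca-5,9-dien-2-ynoate
Conditions: TBSCl, imidazole, DMF, 0 °C → rt
Reagents that add atoms: TBSCl, SMILES CC(C)(C)[Si](C)(C)Cl
Why: routine silylation of the propargylic alcohol, which keeps the C6 oxygen from lactonising later and provides the bulky group that biases the ring closure.

Step 9
Reactants: 19 methyl (4R,5E,9Z)-4,11-bis(TBSO)-6-(TBSO-methyl)-10-(1,3-dioxolan-2-ylmethyl)undeca-5,9-dien-2-ynoate; 20 2-(iodomethyl)-4,4,5,5-tetramethyl-1,3,2-dioxaborolane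
Product: 22 methyl (2Z,4R,5E,9Z)-4,11-bis(TBSO)-6-(TBSO-methyl)-10-(1,3-dioxolan-2-ylmethyl)-2-(Bpin-methyl)undeca-2,5,9-trienoate, via vinylalane 21 (not isolated)
Conditions: i-Bu2AlH (1.3 equiv), HMPA, THF, 0 °C; then 20 (2 equiv), 0 °C → rt
Reagents that add atoms: none
Why: the i-Bu2AlH–HMPA complex adds H–Al syn across the ynoate (conjugate hydroalumination, H to C7 and Al to C11) and the α-aluminoacrylate is C-alkylated by the iodomethylboronate with retention, so CH2Bpin (C13) ends trans to the C6 branch.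

Step 10
Reactants: 22 methyl (2Z,4R,5E,9Z)-4,11-bis(TBSO)-6-(TBSO-methyl)-10-(1,3-dioxolan-2-ylmethyl)-2-(Bpin-methyl)undeca-2,5,9-trienoate
Product: 24 methyl (2Z,4R,5E,9Z)-4,11-bis(TBSO)-6-(TBSO-methyl)-10-(2-oxoethyl)-2-(Bpin-methyl)undeca-2,5,9-trienoate, via collidinium salt 23 (not isolated)
Conditions: TESOTf (2 equiv), 2,4,6-collidine (3 equiv), CH2Cl2, 0 °C; then H2O
Reagents that add atoms: water, SMILES O
Why: silyl triflate/collidine opens the aldehyde-derived dioxolane to a collidinium N,O-acetal that water hydrolyses under buffered conditions (chemoselective acetal cleavage), so the silyl ethers and the unreactive ester-bearing allylboronate survive and the β,γ-unsaturated aldehyde never meets free acid; 24 is used at once.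

Step 11
Reactants: 24 methyl (2Z,4R,5E,9Z)-4,11-bis(TBSO)-6-(TBSO-methyl)-10-(2-oxoethyl)-2-(Bpin-methyl)undeca-2,5,9-trienoate
Product: 26 (3aR,4R,5E,9Z,11aS)-4-(TBSO)-6,10-bis(TBSO-methyl)-3-methylidene-3a,4,7,8,11,11a-hexahydrocyclodeca[b]furan-2(3H)-one, via boron alkoxide 25 (not isolated)
Conditions: Sc(OTf)3 (20 mol%), 4 Å MS, toluene (2 mM, syringe pump), 40 °C
Reagents that add atoms: none
Why: Proposed new method: Sc(OTf)3-activated intramolecular allylboration of the C8 aldehyde through a closed chair transition state forms C7–C8 and the ten-membered carbocycle, and the O-boron alkoxide 25 then attacks the neighbouring ester (5-exo-trig) to close the lactone with loss of MeOBpin; the fixed boronate geometry (C6 branch trans to CH2B) enforces the 7,8-anti, trans-fused lactone, and with H6 eclipsing the alkene (A(1,3) strain against the ester) the tethered aldehyde reaches C7 on the C5 face, anti to OTBS, which gives the target's C7/C8 configuration from 6R (the 3aR label of 26 reflects only the O–Si priority); the closest known reaction type is the intermolecular Lewis-acid-catalysed allylboration/lactonisation of 2-alkoxycarbonyl allylboronates with aldehydes, together with intramolecular allylborations that close medium rings.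

Step 12
Reactants: 26 (3aR,4R,5E,9Z,11aS)-4-(TBSO)-6,10-bis(TBSO-methyl)-3-methylidene-3a,4,7,8,11,11a-hexahydrocyclodeca[b]furan-2(3H)-one
Product: 27 (3aS,4R,5E,9Z,11aS)-4-hydroxy-6,10-bis(hydroxymethyl)-3-methylidene-3a,4,7,8,11,11a-hexahydrocyclodeca[b]furan-2(3H)-one
Conditions: HF·pyridine, pyridine/THF, 0 °C → rt
Reagents that add atoms: none
Why: buffered fluoride desilylation removes all three silyl ethers without base, so the α-methylene lactone is neither opened, translactonised nor attacked in a conjugate sense.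

Step 13
Reactants: 27 (3aS,4R,5E,9Z,11aS)-4-hydroxy-6,10-bis(hydroxymethyl)-3-methylidene-3a,4,7,8,11,11a-hexahydrocyclodeca[b]furan-2(3H)-one
Product: 28 [(3aS,4R,5E,9Z,11aS)-4-hydroxy-3-methylidene-2-oxo-2,3,3a,4,7,8,11,11a-octahydrocyclodeca[b]furan-6,10-diyl]bis(methylene) diacetate
Conditions: AcCl (2.2 equiv), 2,4,6-collidine, CH2Cl2, −78 °C
Reagents that add atoms: acetyl chloride, SMILES CC(Cl)=O
Why: kinetically controlled acylation, in which the two unhindered primary allylic alcohols react much faster than the hindered secondary C6 alcohol at −78 °C, gives the 14,15-diacetate with C6–OH free.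

**Compound list**
1 | 3,3-diethoxyprop-1-yne | C#CC(OCC)OCC | starting material
2 | paraformaldehyde (formaldehyde source) | C=O | starting material
3 | lithium 3,3-diethoxyprop-1-yn-1-ide | [Li]C#CC(OCC)OCC | intermediate
4 | 4,4-diethoxybut-2-yn-1-ol | OCC#CC(OCC)OCC | intermediate
5 | vinylmagnesium chloride | C=C[Mg]Cl | starting material
6 | 3-(diethoxymethyl)-4-ethenyl-2,5-dihydro-1,2-oxamagnesole (chelated alkenylmagnesium alkoxide) | C=CC1=C(C(OCC)OCC)[Mg]OC1 | intermediate
7 | (2E)-2-ethenyl-4,4-diethoxybut-2-en-1-ol | OC/C(C=C)=C/C(OCC)OCC | intermediate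
8 | prop-2-yn-1-ol | C#CCO | starting material
9 | (1,3-dioxolan-2-ylmethyl)magnesium bromide | Br[Mg]CC1OCCO1 | starting material
10 | 4-(1,3-dioxolan-2-ylmethyl)-2,5-dihydro-1,2-oxamagnesole (chelated alkenylmagnesium alkoxide) | C1(CC2OCCO2)=C[Mg]OC1 | intermediate
11 | (2Z)-2-(1,3-dioxolan-2-ylmethyl)-3-iodoprop-2-en-1-ol | OC/C(CC1OCCO1)=C\I | intermediate
12 | 9-{(3E)-3-[(9-BBN-9-yloxy)methyl]-5,5-diethoxypent-3-en-1-yl}-9-BBN (O,C-bis-borylated 7) | CCOC(OCC)/C=C(\CCB1C2CCCC1CCC2)COB1C2CCCC1CCC2 | intermediate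
13 | (2Z,6E)-8,8-diethoxy-2-(1,3-dioxolan-2-ylmethyl)-6-(hydroxymethyl)octa-2,6-dien-1-ol | C1(C/C(CO)=C/CC/C(CO)=C\C(OCC)OCC)OCCO1 | intermediate
14 | 2-[(2Z,6E)-2,6-bis(TBSO-methyl)-8,8-diethoxyocta-2,6-dien-1-yl]-1,3-dioxolane | C1(C/C(CO[Si](C)(C)C(C)(C)C)=C/CC/C(CO[Si](C)(C)C(C)(C)C)=C\C(OCC)OCC)OCCO1 | intermediate
15 | (2E,6Z)-8-(TBSO)-3-(TBSO-methyl)-7-(1,3-dioxolan-2-ylmethyl)octa-2,6-dienal | C1(C/C(CO[Si](C)(C)C(C)(C)C)=C/CC/C(CO[Si](C)(C)C(C)(C)C)=C\C=O)OCCO1 | intermediate
16 | methyl prop-2-ynoate (methyl propiolate) | C#CC(=O)OC | starting material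
17 | methyl 3-(methylzincio)prop-2-ynoate | C[Zn]C#CC(=O)OC | intermediate
18 | methyl (4R,5E,9Z)-4-hydroxy-11-(TBSO)-6-(TBSO-methyl)-10-(1,3-dioxolan-2-ylmethyl)undeca-5,9-dien-2-ynoate | C1(C/C(CO[Si](C)(C)C(C)(C)C)=C/CC/C(CO[Si](C)(C)C(C)(C)C)=C\[C@@H](O)C#CC(=O)OC)OCCO1 | intermediate
19 | methyl (4R,5E,9Z)-4,11-bis(TBSO)-6-(TBSO-methyl)-10-(1,3-dioxolan-2-ylmethyl)undeca-5,9-dien-2-ynoate | C1(C/C(CO[Si](C)(C)C(C)(C)C)=C/CC/C(CO[Si](C)(C)C(C)(C)C)=C\[C@@H](O[Si](C)(C)C(C)(C)C)C#CC(=O)OC)OCCO1 | intermediate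
20 | 2-(iodomethyl)-4,4,5,5-tetramethyl-1,3,2-dioxaborolane | ICB1OC(C)(C)C(C)(C)O1 | starting material
21 | methyl (2E,4R,5E,9Z)-2-(diisobutylalumanyl)-4,11-bis(TBSO)-6-(TBSO-methyl)-10-(1,3-dioxolan-2-ylmethyl)undeca-2,5,9-trienoate (α-aluminoacrylate, Al trans to the C6 branch) | C1(C/C(CO[Si](C)(C)C(C)(C)C)=C/CC/C(CO[Si](C)(C)C(C)(C)C)=C\[C@@H](O[Si](C)(C)C(C)(C)C)/C=C(/[Al](CC(C)C)CC(C)C)C(=O)OC)OCCO1 | intermediate
22 | methyl (2Z,4R,5E,9Z)-4,11-bis(TBSO)-6-(TBSO-methyl)-10-(1,3-dioxolan-2-ylmethyl)-2-(Bpin-methyl)undeca-2,5,9-trienoate | C1(C/C(CO[Si](C)(C)C(C)(C)C)=C/CC/C(CO[Si](C)(C)C(C)(C)C)=C\[C@@H](O[Si](C)(C)C(C)(C)C)/C=C(/CB2OC(C)(C)C(C)(C)O2)C(=O)OC)OCCO1 | intermediate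
23 | 2,4,6-trimethylpyridinium N,O-acetal of 22 at C8 (N-collidinium and 2-(triethylsilyloxy)ethoxy on C8, triflate salt, both C8 epimers) | CC[Si](CC)(CC)OCCOC(C/C(CO[Si](C)(C)C(C)(C)C)=C/CC/C(CO[Si](C)(C)C(C)(C)C)=C\[C@@H](O[Si](C)(C)C(C)(C)C)/C=C(/CB1OC(C)(C)C(C)(C)O1)C(=O)OC)[n+]1c(C)cc(C)cc1C.[O-]S(=O)(=O)C(F)(F)F | intermediate
24 | methyl (2Z,4R,5E,9Z)-4,11-bis(TBSO)-6-(TBSO-methyl)-10-(2-oxoethyl)-2-(Bpin-methyl)undeca-2,5,9-trienoate | O=CC/C(CO[Si](C)(C)C(C)(C)C)=C/CC/C(CO[Si](C)(C)C(C)(C)C)=C\[C@@H](O[Si](C)(C)C(C)(C)C)/C=C(/CB1OC(C)(C)C(C)(C)O1)C(=O)OC | intermediate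
25 | methyl 2-[(1R,2R,3E,7Z,10S)-2-(TBSO)-4,8-bis(TBSO-methyl)-10-(Bpin-oxy)cyclodeca-3,7-dien-1-yl]prop-2-enoate (carbocycle closed, lactone still open) | C=C(C(=O)OC)[C@@H]1[C@@H](OB2OC(C)(C)C(C)(C)O2)C/C(CO[Si](C)(C)C(C)(C)C)=C/CC/C(CO[Si](C)(C)C(C)(C)C)=C\[C@H]1O[Si](C)(C)C(C)(C)C | intermediate
26 | (3aR,4R,5E,9Z,11aS)-4-(TBSO)-6,10-bis(TBSO-methyl)-3-methylidene-3a,4,7,8,11,11a-hexahydrocyclodeca[b]furan-2(3H)-one | C=C1C(=O)O[C@H]2C/C(CO[Si](C)(C)C(C)(C)C)=C/CC/C(CO[Si](C)(C)C(C)(C)C)=C\[C@@H](O[Si](C)(C)C(C)(C)C)[C@H]12 | intermediate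
27 | (3aS,4R,5E,9Z,11aS)-4-hydroxy-6,10-bis(hydroxymethyl)-3-methylidene-3a,4,7,8,11,11a-hexahydrocyclodeca[b]furan-2(3H)-one | C=C1C(=O)O[C@H]2C/C(CO)=C/CC/C(CO)=C\[C@@H](O)[C@H]12 | intermediate
28 | [(3aS,4R,5E,9Z,11aS)-4-hydroxy-3-methylidene-2-oxo-2,3,3a,4,7,8,11,11a-octahydrocyclodeca[b]furan-6,10-diyl]bis(methylene) diacetate (CNP0594234.1) | C=C1C(=O)O[C@H]2C/C(COC(C)=O)=C/CC/C(COC(C)=O)=C\[C@@H](O)[C@H]12 | target

**Step count**
Total steps: 13. Longest linear sequence: 12 (steps 1, 2 and 4–13; step 3 is the one-step side branch).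

**Three steps most likely to fail**

Step 11. The ester-bearing allylboronate is a weak nucleophile, so at 2 mM the ten-membered closure may lose to oligomerisation or to isomerisation of 24 into the conjugated enal. The facial preference at C7 also rests only on a transition-state argument.

Step 10. The liberated β,γ-unsaturated aldehyde 24 can slip into conjugation (C9=C10) or react with the boronate of another molecule on concentration. The fallback does not isolate it and sets out from 22. The dioxolane is cleaved in the cyclisation flask itself (Sc(OTf)3 30 mol%, H2O 5 equiv, MeNO2/toluene, 2 mM, rt → 40 °C). The aldehyde is then released slowly and trapped by the boronate as it forms, passing through 24 and 25 without accumulation. This comes back to the route at 26 and forms no new compound (entry F0); its own risk is partial loss of silyl groups under the wet Lewis acid.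

Step 9. The hydride may attack the ester, the hindered vinylalane may alkylate slowly with the iodomethylboronate, and the α-aluminoacrylate may lose its geometry through the allenolate. The fallback avoids aluminium and sets out from 19. Bu3SnH with Pd(PPh3)4 adds syn with tin α to the ester, giving the α-stannyl enoate F1. I2 gives the α-iodo enoate F2 with retention. Negishi coupling of F2 with (pinacolboryl)methylzinc iodide (made from 20 and Zn) under Pd(PPh3)4 installs CH2Bpin trans to the C6 branch and comes back to the route at 22.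

**Further compounds**
F0 | step 10 | none | none
F1 | step 9 | methyl (2E,4R,5E,9Z)-4,11-bis(TBSO)-6-(TBSO-methyl)-10-(1,3-dioxolan-2-ylmethyl)-2-(tributylstannyl)undeca-2,5,9-trienoate | C1(C/C(CO[Si](C)(C)C(C)(C)C)=C/CC/C(CO[Si](C)(C)C(C)(C)C)=C\[C@@H](O[Si](C)(C)C(C)(C)C)/C=C(/[Sn](CCCC)(CCCC)CCCC)C(=O)OC)OCCO1
F2 | step 9 | methyl (2E,4R,5E,9Z)-4,11-bis(TBSO)-6-(TBSO-methyl)-10-(1,3-dioxolan-2-ylmethyl)-2-iodoundeca-2,5,9-trienoate | C1(C/C(CO[Si](C)(C)C(C)(C)C)=C/CC/C(CO[Si](C)(C)C(C)(C)C)=C\[C@@H](O[Si](C)(C)C(C)(C)C)/C=C(/I)C(=O)OC)OCCO1
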